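## Retrosynthetic overview

1. The C8 glycolate and C14 acetate go on last. C13 comes from a Mannich/elimination on the cis-fused C6–C7 butanolide, the last ring formed (lactol from a C6 alcohol and a C12 aldehyde, then oxidation).
2. Enabling feature: with C6 as a ketone and the ring alkene shifted from C1=C10 to C1=C2, the ten-membered ring contains C6(=O)–C5–C4(CH3)–C3–C2=C1, the δ,ε-unsaturated-ketone retron of an anionic oxy-Cope rearrangement. C6 and C1 are also the ends of a potential six-membered ring C6–C7–C8–C9–C10–C1.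
3. The carbocycle is therefore closed at C3–C4 by a four-carbon ring expansion of a cyclohexanol carrying a (Z)-propenyl group on C6 and a vinyl group on C1 (C6–C1 breaks). A C14 aldehyde on C10 later pulls the strained E C1=C2 alkene into the C1=C10 position.
4. The all-equatorial cyclohexanone comes from an enantioselective Diels–Alder reaction (cyclohexene, first ring; sets C1 and C10) and an O6-tethered radical cyclization–oxygenation (sets C7 and C8).
5. Ring order: cyclohexene (step 1), temporary tetrahydrofuran (step 5, opened in step 7), ten-membered ring (step 10), lactone (steps 12 and 13).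

Key step: step 10

Remark on names: ring carbons keep their germacranolide locants throughout: C6 lactone O-carbon, C7 ring-fusion carbon bearing C11, C8 glycolate carbon, C9, C10 (bears C14), C1, C2, C3, C4 (bears the methyl group), C5; lactone carbons C11, C12 (C=O), C13 (=CH2). The six-membered precursors contain C6, C7, C8, C9, C10 and C1. With the ring drawn so that C6→C7→C8→C9→C10 runs counterclockwise, β substituents point to the viewer; the target is 4β-methyl, 6β-O, 7β-C11, 8α-O.

Remark on the chemistry: commercial 1 is an E/Z mixture; only the E isomer is expected to react in step 1.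

## Route

Step 1
Reactants: 1 (E)-buta-1,3-dien-1-yl acetate; 2 (E)-4,4-dimethoxybut-2-enal
Product: 3 (1R,5R,6S)-5-(dimethoxymethyl)-6-formylcyclohex-2-en-1-yl acetate (6β-OAc; 1β-CHO; 10α-CH(OMe)2)
Conditions: (5R)-5-benzyl-2,2,3-trimethylimidazolidin-4-one hydrochloride (20 mol %), MeCN/H2O (95:5), −10 °C to rt
Reagents that add atoms: none
Why: Iminium-catalysed Diels–Alder reaction: the free diene terminus bonds to the enal β-carbon (C10) so the acetoxy carbon (C6) ends next to the formyl carbon (C1), the E-enal fixes CHO and acetal trans, endo addition places OAc cis to CHO, and the benzyl group of the (5R)-catalyst should leave the Re face of the α-carbon open, which sets the absolute configuration of C1 and C10.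

Step 2
Reactants: 3 (1R,5R,6S)-5-(dimethoxymethyl)-6-formylcyclohex-2-en-1-yl acetate
Product: 4 6β-acetoxy-10α-(dimethoxymethyl)-1β-vinylcyclohex-7-ene
Conditions: Ph3PCH3Br, KN(SiMe3)2, THF, −78 to 0 °C
Reagents that add atoms: methyltriphenylphosphonium bromide, C[P+](c1ccccc1)(c1ccccc1)c1ccccc1.[Br-]
Why: Wittig methylenation of the aldehyde at low temperature should outrun enolization and β-elimination of acetate, so C1 keeps its configuration; no new stereocentre.

Step 3
Reactants: 4 6β-acetoxy-10α-(dimethoxymethyl)-1β-vinylcyclohex-7-ene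
Product: 5 10α-(dimethoxymethyl)-1β-vinylcyclohex-7-en-6β-ol
Conditions: K2CO3 (0.2 equiv), MeOH, 0 °C
Reagents that add atoms: none
Why: Base-catalysed transesterification removes the acetate without touching the acetal or the alkenes; no stereocentre is affected.

Step 4
Reactants: 5 10α-(dimethoxymethyl)-1β-vinylcyclohex-7-en-6β-ol
Product: 6 6β-(2-bromo-1-ethoxyethoxy)-10α-(dimethoxymethyl)-1β-vinylcyclohex-7-ene (both epimers at the acetal carbon)
Conditions: ethyl vinyl ether, N-bromosuccinimide, CH2Cl2, −40 to 0 °C
Reagents that add atoms: ethyl vinyl ether, C=COCC; N-bromosuccinimide, O=C1CCC(=O)N1Br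
Why: Bromoacetalization: the electron-rich vinyl ether is brominated far faster than the other alkenes and the C6 alcohol traps the oxocarbenium ion; the new acetal carbon (future C12) is stereochemically irrelevant.

Step 5
Reactants: 6 6β-(2-bromo-1-ethoxyethoxy)-10α-(dimethoxymethyl)-1β-vinylcyclohex-7-ene
Product: 8 cis-fused bicyclic acetal (ring O6–C12H(OEt)–C11H2–C7; 6β-O; 7β-C11; 8α-OH; 10α-CH(OMe)2; 1β-vinyl), via C8 hydroperoxide 7 (not isolated)
Conditions: n-Bu3SnH (slow addition), dry air, toluene, 0 °C to rt; then PPh3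
Reagents that add atoms: dioxygen, O=O
Why: Ueno–Stork radical cyclization with oxygen capture: the tethered primary radical closes 5-exo-trig on C7 from the face of O6 (cis-fused ring, sets C7), and the C8 radical should be trapped by O2 on the convex face anti to the new C7–C11 bond (sets C8, O8 α), the hydroperoxide being reduced by PPh3.

Step 6
Reactants: 8 cis-fused bicyclic acetal with free 8α-OH
Product: 9 8α-triisopropylsilyl ether of 8
Conditions: i-Pr3SiOTf, 2,6-lutidine, CH2Cl2, −20 °C
Reagents that add atoms: triisopropylsilyl trifluoromethanesulfonate, CC(C)[Si](C(C)C)(C(C)C)OS(=O)(=O)C(F)(F)F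
Why: Silylation of the secondary alcohol; the triisopropylsilyl ether is chosen to survive the Lewis acid, strong base and hydride steps that follow.

Step 7
Reactants: 9 8α-triisopropylsilyl ether of 8
Product: 10 10α-(1,3-dithian-2-yl)-7β-[(1,3-dithian-2-yl)methyl]-8α-(triisopropylsilyloxy)-1β-vinylcyclohexan-6β-ol
Conditions: propane-1,3-dithiol (3 equiv), BF3·OEt2 (0.5 equiv), CH2Cl2, −40 to −10 °C
Reagents that add atoms: propane-1,3-dithiol, SCCCS
Why: Lewis-acid dithioacetalization: both O,O-acetals exchange to 1,3-dithianes, which opens the tetrahydrofuran, frees the C6 hydroxyl and masks C12 and C14 as base-stable aldehyde equivalents; no stereocentre changes.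

Step 8
Reactants: 10 bis-dithiane cyclohexan-6β-ol
Product: 11 10α-(1,3-dithian-2-yl)-7β-[(1,3-dithian-2-yl)methyl]-8α-(triisopropylsilyloxy)-1β-vinylcyclohexan-6-one (all four substituents equatorial)
Conditions: Dess–Martin periodinane, pyridine, CH2Cl2, 0 °C
Reagents that add atoms: none
Why: Dess–Martin oxidation of the secondary alcohol under buffered conditions; the α-stereocentres C1 and C7 are already in their equatorial (thermodynamic) configuration, so they should not scramble.

Step 9
Reactants: 11 all-equatorial cyclohexan-6-one; 12 (Z)-1-bromoprop-1-ene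
Product: 13 6α-[(Z)-prop-1-enyl]-10α-(1,3-dithian-2-yl)-7β-[(1,3-dithian-2-yl)methyl]-8α-(triisopropylsilyloxy)-1β-vinylcyclohexan-6β-ol
Conditions: 12, t-BuLi (2 equiv), THF/Et2O, −78 °C; CeCl3, −78 °C; then 11, −78 °C; aqueous work-up
Reagents that add atoms: none
Why: Organocerium 1,2-addition (low basicity suppresses enolization of the α-vinyl ketone): the alkenyl reagent keeps its Z geometry and should enter equatorially, giving the axial 6β tertiary alcohol with the propenyl and vinyl groups trans-diequatorial.

Step 10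
Reactants: 13 6α-[(Z)-prop-1-enyl]-1β-vinylcyclohexan-6β-ol
Product: 16 (1E)-4β-methyl-10α-(1,3-dithian-2-yl)-7β-[(1,3-dithian-2-yl)methyl]-8α-(triisopropylsilyloxy)cyclodec-1-en-6-one, via potassium alkoxide 14 (not isolated), via potassium enolate 15 (not isolated)
Conditions: KH (3 equiv), 18-crown-6, THF (0.02 M), 0 to 40 °C; then AcOH, −78 °C
Reagents that add atoms: none
Why: Deprotonation gives alkoxide 14, whose oxyanion weakens the C6–C1 bond so that the 1,5-diene C4=C5–C6–C1–C2=C3 undergoes a concerted [3,3]-sigmatropic (anionic oxy-Cope) rearrangement in which C3–C4 forms as C6–C1 breaks, giving enolate 15 and, on kinetic protonation, ketone 16. The closest known reaction type is the anionic oxy-Cope ring expansion of trans-1,2-dialkenylcyclohexanols to (E)-cyclodec-5-enones. The ten-membered ring is closed not by an end-to-end cyclization but by a four-atom ring expansion through a six-membered chair-like transition state in which both alkenyl groups are equatorial on the cyclohexane chair (a trans-decalin-like array), so high dilution is not essential. The new stereocentre C4 is set by chirality transfer from C6 and C1: in that chair the Z-methyl group is axial and C3 bonds to the face of C4 that leaves the methyl group β, while the equatorial C10 substituent makes the new C1=C2 bond E; C7, C8 and C10 are untouched. The step needs the chair over the boat transition state and rearrangement over alkoxide fragmentation or enolate equilibration (which would expose the C8 silyloxy group to β-elimination); this is secured by the all-equatorial substitution that anchors the reactive chair, the axial oxyanion, the absence of any other 1,5-diene or free carbonyl group (both aldehydes are dithianes) and the cold acetic acid quench.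

Step 11
Reactants: 16 (1E)-cyclodec-1-en-6-one
Product: 17 (1E)-4β-methyl-10α-(1,3-dithian-2-yl)-7β-[(1,3-dithian-2-yl)methyl]-8α-(triisopropylsilyloxy)cyclodec-1-en-6β-ol
Conditions: LiBH(s-Bu)3, THF, −78 °C; aqueous work-up
Reagents that add atoms: none
Why: Bulky-hydride ketone reduction: hydride should approach from the ring periphery, anti to the C7 side chain, on the conformer delivered by the rearrangement (carbonyl oxygen on the β face), giving the 6β alcohol cis to C11.

Step 12
Reactants: 17 (1E)-cyclodec-1-en-6β-ol bis-dithiane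
Product: 19 lactol enal (ring C6–O–C12H(OH)–C11H2–C7 cis-fused; ring-cis C1=C10 bearing the C14 aldehyde; 4β-methyl; 8α-OSi(i-Pr)3), via β,γ-unsaturated aldehyde lactol 18 (not isolated)
Conditions: MeI, CaCO3, MeCN/H2O (9:1), 45 °C; then 1,8-diazabicyclo[5.4.0]undec-7-ene (cat.), CH2Cl2, 0 °C
Reagents that add atoms: water, O
Why: Alkylative thioacetal hydrolysis frees both aldehydes without electrophilic attack on the strained alkene; the C12 aldehyde closes the five-membered lactol on the cis C6 hydroxyl, and base moves the E C1=C2 bond into conjugation with the C14 aldehyde to give the thermodynamic ring-cis enal (C2 trans to CHO), which removes the C10 stereocentre.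

Step 13
Reactants: 19 lactol enal
Product: 20 cis-fused 12,6-lactone enal (C12=O; C14 aldehyde on ring-cis C1=C10; 8α-OSi(i-Pr)3)
Conditions: 2,2,6,6-tetramethylpiperidin-1-oxyl (cat.), PhI(OAc)2, CH2Cl2, rt
Reagents that add atoms: none
Why: Oxoammonium oxidation of the lactol to the γ-lactone; the enal and the silyl ether are inert, and the cis ring fusion is already fixed.

Step 14
Reactants: 20 cis-fused lactone enal
Product: 21 cis-fused lactone with 14-hydroxy group (C10–CH2OH on ring-cis C1=C10; 8α-OSi(i-Pr)3)
Conditions: NaBH4, CeCl3·7H2O, MeOH, −40 °C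
Reagents that add atoms: none
Why: Luche reduction gives clean 1,2-reduction of the enal and leaves the lactone untouched; no new stereocentre.

Step 15
Reactants: 21 14-hydroxy lactone
Product: 22 14-O-tert-butyldimethylsilyl ether of 21
Conditions: t-BuMe2SiCl, imidazole, DMF, 0 °C
Reagents that add atoms: tert-butyldimethylsilyl chloride, CC(C)(C)[Si](C)(C)Cl
Why: Silylation of the primary allylic alcohol removes the only acidic proton and acyl-free oxygen before the enolate step.

Step 16
Reactants: 22 bis-silyl lactone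
Product: 24 11-(dimethylaminomethyl) lactone (either configuration at C11), via lithium enolate 23 (not isolated)
Conditions: LiN(i-Pr)2, THF, −78 °C; then Me2N=CH2 I (Eschenmoser's salt), −78 to 0 °C
Reagents that add atoms: N,N-dimethylmethyleneiminium iodide, C=[N+](C)C.[I-]
Why: Mannich reaction of the lactone lithium enolate with the preformed iminium salt; the new C11 centre is removed in the next step, so its configuration does not matter.

Step 17
Reactants: 24 11-(dimethylaminomethyl) lactone
Product: 26 α-methylene lactone bis-silyl ether (C11=C13H2; 8α-OSi(i-Pr)3; 14-OSiMe2t-Bu), via trimethylammonium iodide 25 (not isolated)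
Conditions: MeI, MeOH, rt; then aqueous NaHCO3, CH2Cl2
Reagents that add atoms: none
Why: N-quaternization followed by E1cB (Hofmann-type) elimination of trimethylamine gives the exocyclic C11=C13 alkene under mild base.

Step 18
Reactants: 26 α-methylene lactone bis-silyl ether
Product: 27 8α,14-diol of the α-methylene lactone
Conditions: Bu4NF, AcOH (1:1), THF, 0 °C to rt
Reagents that add atoms: none
Why: Fluoride desilylation of both ethers; acetic acid buffering should suppress conjugate addition to the methylene lactone and translactonization to O8.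

Step 19
Reactants: 27 8α,14-diol
Product: 28 14-acetate 8α-alcohol
Conditions: Ac2O (1.1 equiv), 2,4,6-collidine, CH2Cl2, −20 °C
Reagents that add atoms: acetic anhydride, CC(=O)OC(C)=O
Why: Kinetically selective acylation of the primary allylic alcohol over the hindered secondary C8 alcohol.

Step 20
Reactants: 28 14-acetate 8α-alcohol; 29 2-[(tert-butyldimethylsilyl)oxy]acetic acid
Product: 30 8-O-[2-(tert-butyldimethylsilyloxy)acetyl] derivative of 28
Conditions: EDC·HCl, 4-(dimethylamino)pyridine (cat.), CH2Cl2, 0 °C to rt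
Reagents that add atoms: none
Why: Steglich esterification of the secondary alcohol with retention at C8; the silyl group prevents self-acylation of the glycolic acid.

Step 21
Reactants: 30 silyl-protected glycolate
Product: 31 target compound CNP0156635.1
Conditions: HF·pyridine, pyridine/THF, 0 °C
Reagents that add atoms: none
Why: Acidic fluoride cleavage of the primary silyl ether leaves both esters and the α-methylene lactone intact.

## Compound list

1 | (E)-buta-1,3-dien-1-yl acetate | CC(=O)O/C=C/C=C | starting material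
2 | (E)-4,4-dimethoxybut-2-enal | COC(OC)/C=C/C=O | starting material
3 | (1R,5R,6S)-5-(dimethoxymethyl)-6-formylcyclohex-2-en-1-yl acetate | CC(=O)O[C@@H]1C=CC[C@@H](C(OC)OC)[C@@H]1C=O | intermediate
4 | 6β-acetoxy-10α-(dimethoxymethyl)-1β-vinylcyclohex-7-ene | CC(=O)O[C@@H]1C=CC[C@@H](C(OC)OC)[C@@H]1C=C | intermediate
5 | 10α-(dimethoxymethyl)-1β-vinylcyclohex-7-en-6β-ol | O[C@@H]1C=CC[C@@H](C(OC)OC)[C@@H]1C=C | intermediate
6 | 6β-(2-bromo-1-ethoxyethoxy)-10α-(dimethoxymethyl)-1β-vinylcyclohex-7-ene | CCOC(CBr)O[C@@H]1C=CC[C@@H](C(OC)OC)[C@@H]1C=C | intermediate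
7 | C8 hydroperoxide of bicyclic acetal 8 | CCOC1C[C@@H]2[C@@H](OO)C[C@@H](C(OC)OC)[C@H](C=C)[C@@H]2O1 | intermediate (not isolated)
8 | cis-fused bicyclic acetal, 8α-OH | CCOC1C[C@@H]2[C@@H](O)C[C@@H](C(OC)OC)[C@H](C=C)[C@@H]2O1 | intermediate
9 | 8α-triisopropylsilyl ether of 8 | CCOC1C[C@@H]2[C@@H](O[Si](C(C)C)(C(C)C)C(C)C)C[C@@H](C(OC)OC)[C@H](C=C)[C@@H]2O1 | intermediate
10 | 10α-(1,3-dithian-2-yl)-7β-[(1,3-dithian-2-yl)methyl]-8α-(triisopropylsilyloxy)-1β-vinylcyclohexan-6β-ol | O[C@H]1[C@@H](C=C)[C@H](C2SCCCS2)C[C@H](O[Si](C(C)C)(C(C)C)C(C)C)[C@H]1CC3SCCCS3 | intermediate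
11 | corresponding cyclohexan-6-one (all substituents equatorial) | O=C1[C@@H](C=C)[C@H](C2SCCCS2)C[C@H](O[Si](C(C)C)(C(C)C)C(C)C)[C@H]1CC3SCCCS3 | intermediate
12 | (Z)-1-bromoprop-1-ene | C/C=C\Br | starting material
13 | 6α-[(Z)-prop-1-enyl]-1β-vinylcyclohexan-6β-ol (substituents as in 11) | O[C@@]1(/C=C\C)[C@@H](C=C)[C@H](C2SCCCS2)C[C@H](O[Si](C(C)C)(C(C)C)C(C)C)[C@H]1CC3SCCCS3 | intermediate
14 | potassium alkoxide of 13 | [K+].[O-][C@@]1(/C=C\C)[C@@H](C=C)[C@H](C2SCCCS2)C[C@H](O[Si](C(C)C)(C(C)C)C(C)C)[C@H]1CC3SCCCS3 | intermediate (not isolated)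
15 | potassium C5=C6 enolate of 16 | [K+].C1[C@H](O[Si](C(C)C)(C(C)C)C(C)C)[C@@H](CC3SCCCS3)/C([O-])=C/[C@@H](C)C/C=C/[C@@H]1C2SCCCS2 | intermediate (not isolated)
16 | (1E)-4β-methyl-10α-(1,3-dithian-2-yl)-7β-[(1,3-dithian-2-yl)methyl]-8α-(triisopropylsilyloxy)cyclodec-1-en-6-one | O=C1C[C@@H](C)C/C=C/[C@H](C2SCCCS2)C[C@H](O[Si](C(C)C)(C(C)C)C(C)C)[C@H]1CC3SCCCS3 | intermediate
17 | corresponding cyclodec-1-en-6β-ol | O[C@H]1C[C@@H](C)C/C=C/[C@H](C2SCCCS2)C[C@H](O[Si](C(C)C)(C(C)C)C(C)C)[C@H]1CC3SCCCS3 | intermediate
18 | lactol with (1E)-alkene and C10 formyl group | C1C(O)O[C@H]2C[C@@H](C)C/C=C/[C@H](C=O)C[C@H](O[Si](C(C)C)(C(C)C)C(C)C)[C@@H]12 | intermediate (not isolated)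
19 | lactol with ring-cis C1=C10 enal | C1C(O)O[C@H]2C[C@@H](C)CC/C=C(/C=O)C[C@H](O[Si](C(C)C)(C(C)C)C(C)C)[C@@H]12 | intermediate
20 | cis-fused 12,6-lactone enal | C1C(=O)O[C@H]2C[C@@H](C)CC/C=C(/C=O)C[C@H](O[Si](C(C)C)(C(C)C)C(C)C)[C@@H]12 | intermediate
21 | 14-hydroxy lactone | C1C(=O)O[C@H]2C[C@@H](C)CC/C=C(/CO)C[C@H](O[Si](C(C)C)(C(C)C)C(C)C)[C@@H]12 | intermediate
22 | 14-O-tert-butyldimethylsilyl lactone | C1C(=O)O[C@H]2C[C@@H](C)CC/C=C(/CO[Si](C)(C)C(C)(C)C)C[C@H](O[Si](C(C)C)(C(C)C)C(C)C)[C@@H]12 | intermediate
23 | lithium enolate of 22 | [Li+].C1=C([O-])O[C@H]2C[C@@H](C)CC/C=C(/CO[Si](C)(C)C(C)(C)C)C[C@H](O[Si](C(C)C)(C(C)C)C(C)C)[C@@H]12 | intermediate (not isolated)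
24 | 11-(dimethylaminomethyl) lactone | CN(C)CC1C(=O)O[C@H]2C[C@@H](C)CC/C=C(/CO[Si](C)(C)C(C)(C)C)C[C@H](O[Si](C(C)C)(C(C)C)C(C)C)[C@@H]12 | intermediate
25 | trimethylammonium iodide of 24 | [I-].C[N+](C)(C)CC1C(=O)O[C@H]2C[C@@H](C)CC/C=C(/CO[Si](C)(C)C(C)(C)C)C[C@H](O[Si](C(C)C)(C(C)C)C(C)C)[C@@H]12 | intermediate (not isolated)
26 | α-methylene lactone bis-silyl ether | C=C1C(=O)O[C@H]2C[C@@H](C)CC/C=C(/CO[Si](C)(C)C(C)(C)C)C[C@H](O[Si](C(C)C)(C(C)C)C(C)C)[C@@H]12 | intermediate
27 | α-methylene lactone 8α,14-diol | C=C1C(=O)O[C@H]2C[C@@H](C)CC/C=C(/CO)C[C@H](O)[C@@H]12 | intermediate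
28 | 14-acetate 8α-alcohol | C=C1C(=O)O[C@H]2C[C@@H](C)CC/C=C(/COC(C)=O)C[C@H](O)[C@@H]12 | intermediate
29 | 2-[(tert-butyldimethylsilyl)oxy]acetic acid | OC(=O)CO[Si](C)(C)C(C)(C)C | starting material
30 | 8-O-[2-(tert-butyldimethylsilyloxy)acetyl] 14-acetate | C=C1C(=O)O[C@H]2C[C@@H](C)CC/C=C(/COC(C)=O)C[C@H](OC(=O)CO[Si](C)(C)C(C)(C)C)[C@@H]12 | intermediate
31 | CNP0156635.1 | C=C1C(=O)O[C@H]2C[C@@H](C)CC/C=C(/COC(C)=O)C[C@H](OC(=O)CO)[C@@H]12 | target

## Step count and risks

Total step count: 21. Longest linear sequence: 21 steps (from 1 and 2 to 31).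

Steps most likely to fail:

1. Step 10. What may go wrong: part of the rearrangement runs through a boat-like transition state because the Z-methyl group is axial in the chair, eroding chirality transfer to C4; alkoxide-induced fragmentation is a second possibility.

2. Step 5. What may go wrong: oxygen captures the first radical before it cyclizes, tin hydride reduces the C8 radical before oxygen capture, or oxygen capture at C8 shows poor facial selectivity. Fallback, setting out from 4 and returning at 10: an ionic sequence in which the acetate supplies C11 and C12. Peracid epoxidation of the ring alkene anti to the pseudo-axial acetoxy group should give the epoxy acetate F1. LiN(SiMe3)2 then forms the acetate enolate, which opens the epoxide at C7 in the 5-exo mode with inversion, giving the hydroxy lactone F2 with C11 β and O8 α. Silylation with i-Pr3SiOTf gives the silyl ether F3, reduction with i-Bu2AlH at −78 °C gives the lactol F4, and propane-1,3-dithiol with BF3·OEt2 converts F4 into 10.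

3. Step 11. What may go wrong: poor facial discrimination in hydride delivery to the C6 ketone of the flexible ring, or inversion of the carbonyl conformation before reduction. Fallback, setting out from 16 and returning at 17: if the 6α alcohol F5 predominates (it could also be made on purpose with a small hydride such as NaBH4), Mitsunobu reaction with 4-nitrobenzoic acid, PPh3 and diisopropyl azodicarboxylate inverts C6 to give the 6β 4-nitrobenzoate F6, and K2CO3 in MeOH releases 17.

## Further compounds

F1 | step 5 | 7α,8α-epoxide of 4 (epoxy acetate) | CC(=O)O[C@@H]1[C@H]2O[C@H]2C[C@@H](C(OC)OC)[C@@H]1C=C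
F2 | step 5 | cis-fused hydroxy lactone (C12=O analogue of 8) | O=C1C[C@@H]2[C@@H](O)C[C@@H](C(OC)OC)[C@H](C=C)[C@@H]2O1
F3 | step 5 | 8α-triisopropylsilyl ether of F2 | O=C1C[C@@H]2[C@@H](O[Si](C(C)C)(C(C)C)C(C)C)C[C@@H](C(OC)OC)[C@H](C=C)[C@@H]2O1
F4 | step 5 | lactol from F3 | OC1C[C@@H]2[C@@H](O[Si](C(C)C)(C(C)C)C(C)C)C[C@@H](C(OC)OC)[C@H](C=C)[C@@H]2O1
F5 | step 11 | 6α alcohol (C6 epimer of 17) | O[C@@H]1C[C@@H](C)C/C=C/[C@H](C2SCCCS2)C[C@H](O[Si](C(C)C)(C(C)C)C(C)C)[C@H]1CC3SCCCS3
F6 | step 11 | 6β 4-nitrobenzoate of 17 | O=C(O[C@H]1C[C@@H](C)C/C=C/[C@H](C2SCCCS2)C[C@H](O[Si](C(C)C)(C(C)C)C(C)C)[C@H]1CC3SCCCS3)c1ccc(cc1)[N+](=O)[O-]
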